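**Retrosynthetic overview**

1. Numbering (daucane): five-membered ring C1(15-CH3)–C2–C3–C4(OH, iPr)–C5(H); seven-membered ring C1–C5–C6(O-aroyl)–C7H2–C8(=C14H2)–C9(OH)–C10H2; β is the face of the C15 methyl.
2. Endgame: the 4-hydroxybenzoate comes from acylation of the 6α-OH (phenol masked as acetate); the C9 configuration comes from MnO2 oxidation and Luche reduction of a C9 epimer mixture.
3. Key disconnection: the seven-membered ring is formed last, from cyclopentane 1,5-dialdehyde 13 and 2-bromo-3-(trimethylsilyl)propene in one pot. Vinyllithium addition makes C8–C9, then an intramolecular Hosomi–Sakurai allylation makes C6–C7 and closes the ring ([5+2] annulation).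
4. Enabling feature: the array C6(O)–C7H2–C8(=C14H2)–C9(O) of the seven-membered ring is a 2-methylene-1,4-diol. It is the adduct of one C3 unit, acting as vinyl anion at C8 and allyl anion at C7, to two aldehyde carbons (C9 and C6) that both hang on the five-membered ring (via C10–C1 and on C5).
5. Ring order: the five-membered ring is present from commercial 3-methylcyclopent-2-en-1-one, and its C5/C1/C4 triad is built from (S)-3-methylcyclopent-2-en-1-ol by silicon-tethered radical cyclization with allyl transfer, Tamao oxidation and isopropyl addition; the seven-membered ring follows in step 10.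

Key step: step 10

Remark: compounds 1, 3, 5, 10, 14 and 19 are taken as catalogue materials; C9 is formed without control in step 10 on purpose, because both epimers converge in step 11.

**Route**

Step 1
Reactants: 1 3-methylcyclopent-2-en-1-one
Product: 2 (S)-3-methylcyclopent-2-en-1-ol
Conditions: (R)-tetrahydro-1-methyl-3,3-diphenyl-1H,3H-pyrrolo[1,2-c][1,3,2]oxazaborole (10 mol %), BH3·SMe2, THF, −20 °C; MeOH, aq. work-up
Reagents that add atoms: none
Why: Corey–Bakshi–Shibata reduction, in which the oxazaborolidine–borane complex binds the ketone with the alkenyl arm as the large group and delivers hydride to one carbonyl face, should set the carbinol centre (future C4, a temporary centre that relays chirality to C5 and C1) as S.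

Step 2
Reactants: 2 (S)-3-methylcyclopent-2-en-1-ol; 3 (bromomethyl)chlorodimethylsilane
Product: 4 (S)-(bromomethyl)dimethyl[(3-methylcyclopent-2-en-1-yl)oxy]silane
Conditions: Et3N, 4-(dimethylamino)pyridine (cat.), CH2Cl2, 0 °C
Reagents that add atoms: none
Why: O-silylation of a secondary alcohol by a chlorosilane should install the bromomethylsilyl radical tether on the carbinol oxygen without touching the stereocentre.

Step 3
Reactants: 4 (S)-(bromomethyl)dimethyl[(3-methylcyclopent-2-en-1-yl)oxy]silane; 5 allyltributylstannane
Product: 6 cis-fused 6-allyl-3,3,6-trimethyl-2-oxa-3-silabicyclo[3.3.0]octane (allyl on the face of the two ring-fusion hydrogens)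
Conditions: 5 (3 equiv), 2,2′-azobis(2-methylpropionitrile) (0.2 equiv), benzene, 80 °C
Reagents that add atoms: none
Why: Silicon-tethered 5-exo-trig radical cyclization followed by Keck allyl transfer should set C5 and the quaternary C1 from the carbinol centre, because the α-silyl radical can only add to C5 on the face of the tethering oxygen (cis-fused oxasilolane) and the resulting tertiary C1 radical takes the allyl group from the stannane on the convex face, anti to the new C5–CH2 bond.

Step 4
Reactants: 6 cis-fused 6-allyl-3,3,6-trimethyl-2-oxa-3-silabicyclo[3.3.0]octane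
Product: 7 3-allyl-2-(hydroxymethyl)-3-methylcyclopentan-1-ol (1-OH, 2-CH2OH and 3-CH3 all cis; allyl on the other face)
Conditions: 30% H2O2, KF, KHCO3, THF/MeOH, rt
Reagents that add atoms: hydrogen peroxide (OO)
Why: Tamao–Fleming oxidation replaces the C–Si bond of the alkoxysilane by C–OH with retention, which should unmask the C6 hydroxymethyl group cis to the ring hydroxyl.

Step 5
Reactants: 7 3-allyl-2-(hydroxymethyl)-3-methylcyclopentan-1-ol
Product: 8 3-allyl-3-methyl-2-[(triethylsilyloxy)methyl]cyclopentan-1-ol (same relative configuration as 7)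
Conditions: Et3SiCl (1.05 equiv), imidazole, CH2Cl2, −78 °C
Reagents that add atoms: chlorotriethylsilane (CC[Si](Cl)(CC)CC)
Why: Kinetic silylation should discriminate the unhindered primary hydroxyl from the ring secondary hydroxyl, which stays free for the oxidation that follows.

Step 6
Reactants: 8 3-allyl-3-methyl-2-[(triethylsilyloxy)methyl]cyclopentan-1-ol
Product: 9 3-allyl-3-methyl-2-[(triethylsilyloxy)methyl]cyclopentan-1-one (CH2OSiEt3 cis to CH3, trans to allyl)
Conditions: Dess–Martin periodinane, pyridine, CH2Cl2, 0 °C to rt
Reagents that add atoms: none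
Why: Dess–Martin oxidation of the secondary alcohol under buffered, non-enolizing conditions should give the ketone without epimerizing the adjacent C5 centre.

Step 7
Reactants: 9 3-allyl-3-methyl-2-[(triethylsilyloxy)methyl]cyclopentan-1-one; 10 isopropylmagnesium chloride
Product: 11 3-allyl-1-isopropyl-3-methyl-2-[(triethylsilyloxy)methyl]cyclopentan-1-ol (OH, CH2OSiEt3 and CH3 all cis; isopropyl and allyl on the other face)
Conditions: 10, anhydrous CeCl3, THF, −78 to 0 °C; aq. NH4Cl
Reagents that add atoms: none
Why: CeCl3-promoted Grignard 1,2-addition, which suppresses enolization and β-hydride reduction, should occur on the cyclopentanone face anti to the adjacent C5 CH2OSiEt3 group and so set C4 with its hydroxyl cis to C6 and to the C1 methyl.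

Step 8
Reactants: 11 3-allyl-1-isopropyl-3-methyl-2-[(triethylsilyloxy)methyl]cyclopentan-1-ol
Product: 12 5-allyl-2-hydroxy-2-isopropyl-5-methylcyclopentane-1-carbaldehyde (CHO, OH and CH3 all cis)
Conditions: (COCl)2, DMSO, CH2Cl2, −78 to −40 °C; Et3N, −78 to 0 °C
Reagents that add atoms: none
Why: Swern conditions cleave and oxidize a primary triethylsilyl ether directly to the aldehyde (one-pot desilylation–oxidation), while the tertiary hydroxyl cannot be oxidized.

Step 9
Reactants: 12 5-allyl-2-hydroxy-2-isopropyl-5-methylcyclopentane-1-carbaldehyde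
Product: 13 2-hydroxy-2-isopropyl-5-methyl-5-(2-oxoethyl)cyclopentane-1-carbaldehyde (CHO, OH and CH3 all cis)
Conditions: O3, CH2Cl2, −78 °C; PPh3, −78 °C to rt
Reagents that add atoms: ozone ([O-][O+]=O)
Why: Ozonolysis of the terminal alkene with reductive work-up should give the C9 aldehyde and leave all stereocentres untouched.

Step 10
Reactants: 13 2-hydroxy-2-isopropyl-5-methyl-5-(2-oxoethyl)cyclopentane-1-carbaldehyde; 14 2-bromo-3-(trimethylsilyl)propene
Product: 17 dauc-8(14)-ene-4β,6α,9-triol (both C9 epimers; H-5 α; trans ring fusion), via 2-lithio-3-(trimethylsilyl)propene 15 (not isolated), via dilithium alkoxide of the C9 vinyl adduct 16 (not isolated)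
Conditions: 14 (2.1 equiv), tert-butyllithium (4.2 equiv), Et2O, −78 °C; then 13, −78 °C; then BF3·OEt2 (4 equiv), CH2Cl2, −78 to −40 °C; aq. NaHCO3
Reagents that add atoms: none
Why: Bromine–lithium exchange gives vinyllithium 15, one equivalent of which is consumed by the tertiary C4–OH (whose alkoxide further shields the neighbouring C6 aldehyde) while the second adds to the unhindered C9 aldehyde to give 16; BF3·OEt2 then activates the remaining C6 aldehyde, which is attacked by the terminal CH2 of the tethered allylsilane (anti SE2′, Hosomi–Sakurai) with loss of Me3SiF, forming C6–C7 and unveiling the C8=C14 methylene. The closest known reaction type is annulation with 2-bromo-3-(trimethylsilyl)propene as a bifunctional conjunctive reagent (vinyl-metal carbonyl addition followed by intramolecular allylsilane–carbonyl cyclization), applied here to a 1,5-dialdehyde so that two C–C bonds, the ring, the exocyclic alkene and both carbinols arise in one operation. The seven-membered ring closes in a 7-exo-trig mode at the carbonyl, with the allylsilane π bond endocyclic to the forming ring. C6 is set by the substrate: the aldehyde should react in the rotamer with C=O eclipsing C5–H (formyl H between the fully substituted C1 and C4), and the tether delivers C7 anti to the C5–C4 bond, which places the new C6–O on the face of H-5 (6α) and leaves C5, C1 and C4 untouched; C9 forms as an epimer mixture and is set in steps 11 and 13. The step needs chemoselectivity between the two aldehydes, secured by the steric gap between the CH2CHO group and the C6 aldehyde flanked by a quaternary and a fully substituted carbon, and it needs ring closure to outrun intermolecular allylation by the allyltrimethylsilane formed on O–H deprotonation, secured by the tether and the low temperature.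

Step 11
Reactants: 17 dauc-8(14)-ene-4β,6α,9-triol (both C9 epimers)
Product: 18 4β,6α-dihydroxydauc-8(14)-en-9-one
Conditions: activated MnO2, CH2Cl2, rt
Reagents that add atoms: none
Why: MnO2 oxidizes only the allylic C9 alcohol, so both C9 epimers should converge on one α-methylene ketone while the homoallylic C6 and tertiary C4 hydroxyls remain.

Step 12
Reactants: 18 4β,6α-dihydroxydauc-8(14)-en-9-one; 19 4-acetoxybenzoyl chloride
Product: 20 6α-(4-acetoxybenzoyloxy)-4β-hydroxydauc-8(14)-en-9-one
Conditions: Et3N, 4-(dimethylamino)pyridine (cat.), CH2Cl2, 0 °C to rt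
Reagents that add atoms: none
Why: Nucleophile-catalysed acylation by an acid chloride should take place at the only acylable hydroxyl, the secondary C6–OH, since the tertiary C4–OH is inert under these conditions.

Step 13
Reactants: 20 6α-(4-acetoxybenzoyloxy)-4β-hydroxydauc-8(14)-en-9-one
Product: 21 6α-(4-acetoxybenzoyloxy)dauc-8(14)-ene-4β,9β-diol
Conditions: NaBH4, CeCl3·7H2O, MeOH, −78 °C
Reagents that add atoms: none
Why: Luche 1,2-reduction of the enone, with hydride approaching C9 from the α face opposite the pseudoaxial C15 methyl on C1 (1,3-relationship), should give the 9β-alcohol and spare both esters at low temperature.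

Step 14
Reactants: 21 6α-(4-acetoxybenzoyloxy)dauc-8(14)-ene-4β,9β-diol
Product: 22 6α-(4-hydroxybenzoyloxy)dauc-8(14)-ene-4β,9β-diol (target)
Conditions: pyrrolidine (1.5 equiv), CH2Cl2, 0 °C
Reagents that add atoms: none
Why: Chemoselective aminolysis of the phenolic acetate, which is far more electrophilic than the alkyl benzoate, should release the phenol and give the target.

**Compound list**

1 | 3-methylcyclopent-2-en-1-one | CC1=CC(=O)CC1 | starting material
2 | (S)-3-methylcyclopent-2-en-1-ol | CC1=C[C@@H](O)CC1 | intermediate
3 | (bromomethyl)chlorodimethylsilane | C[Si](C)(Cl)CBr | starting material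
4 | (S)-(bromomethyl)dimethyl[(3-methylcyclopent-2-en-1-yl)oxy]silane | CC1=C[C@@H](O[Si](C)(C)CBr)CC1 | intermediate
5 | allyltributylstannane | C=CC[Sn](CCCC)(CCCC)CCCC | starting material
6 | cis-fused 6-allyl-3,3,6-trimethyl-2-oxa-3-silabicyclo[3.3.0]octane (allyl on the face of the ring-fusion hydrogens, 6-CH3 on the face of the silicon-bearing ring) | C1[C@@H]2[C@](C)(CC[C@@H]2O[Si]1(C)C)CC=C | intermediate
7 | 3-allyl-2-(hydroxymethyl)-3-methylcyclopentan-1-ol (OH, CH2OH and CH3 all cis) | OC[C@@H]1[C@](C)(CC[C@@H]1O)CC=C | intermediate
8 | 3-allyl-3-methyl-2-[(triethylsilyloxy)methyl]cyclopentan-1-ol (OH, CH2OSiEt3 and CH3 all cis) | CC[Si](CC)(CC)OC[C@@H]1[C@](C)(CC[C@@H]1O)CC=C | intermediate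
9 | 3-allyl-3-methyl-2-[(triethylsilyloxy)methyl]cyclopentan-1-one (CH2OSiEt3 cis to CH3) | CC[Si](CC)(CC)OC[C@@H]1[C@](C)(CCC1=O)CC=C | intermediate
10 | isopropylmagnesium chloride | CC(C)[Mg]Cl | starting material
11 | 3-allyl-1-isopropyl-3-methyl-2-[(triethylsilyloxy)methyl]cyclopentan-1-ol (OH, CH2OSiEt3 and CH3 all cis) | CC[Si](CC)(CC)OC[C@@H]1[C@](C)(CC[C@@]1(O)C(C)C)CC=C | intermediate
12 | 5-allyl-2-hydroxy-2-isopropyl-5-methylcyclopentane-1-carbaldehyde (CHO, OH and CH3 all cis) | O=C[C@@H]1[C@](C)(CC[C@@]1(O)C(C)C)CC=C | intermediate
13 | 2-hydroxy-2-isopropyl-5-methyl-5-(2-oxoethyl)cyclopentane-1-carbaldehyde (CHO, OH and CH3 all cis) | O=C[C@@H]1[C@](C)(CC[C@@]1(O)C(C)C)CC=O | intermediate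
14 | 2-bromo-3-(trimethylsilyl)propene | C=C(Br)C[Si](C)(C)C | starting material
15 | 2-lithio-3-(trimethylsilyl)propene | [Li]C(=C)C[Si](C)(C)C | intermediate
16 | dilithium alkoxide of 2-hydroxy-5-[2-hydroxy-3-(trimethylsilylmethyl)but-3-en-1-yl]-2-isopropyl-5-methylcyclopentane-1-carbaldehyde (both C9 epimers) | O=C[C@@H]1[C@](C)(CC[C@@]1(O[Li])C(C)C)CC(O[Li])C(=C)C[Si](C)(C)C | intermediate
17 | dauc-8(14)-ene-4β,6α,9-triol (both C9 epimers; trans-fused, H-5 α) | C=C1C[C@H](O)[C@@H]2[C@](C)(CC[C@@]2(O)C(C)C)CC1O | intermediate
18 | 4β,6α-dihydroxydauc-8(14)-en-9-one | C=C1C[C@H](O)[C@@H]2[C@](C)(CC[C@@]2(O)C(C)C)CC1=O | intermediate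
19 | 4-acetoxybenzoyl chloride | CC(=O)Oc1ccc(cc1)C(Cl)=O | starting material
20 | 6α-(4-acetoxybenzoyloxy)-4β-hydroxydauc-8(14)-en-9-one | C=C1C[C@H](OC(=O)c2ccc(OC(C)=O)cc2)[C@@H]2[C@](C)(CC[C@@]2(O)C(C)C)CC1=O | intermediate
21 | 6α-(4-acetoxybenzoyloxy)dauc-8(14)-ene-4β,9β-diol | C=C1C[C@H](OC(=O)c2ccc(OC(C)=O)cc2)[C@@H]2[C@](C)(CC[C@@]2(O)C(C)C)C[C@H]1O | intermediate
22 | [(3R,3aS,4S,7R,8aR)-3,7-dihydroxy-8a-methyl-6-methylidene-3-(propan-2-yl)decahydroazulen-4-yl] 4-hydroxybenzoate | C=C1C[C@H](OC(=O)c2ccc(O)cc2)[C@@H]2[C@](C)(CC[C@@]2(O)C(C)C)C[C@H]1O | target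

**Step count and risks**

Total step count: 14. Longest linear sequence: 14 steps (fully linear from 1).

Steps most likely to fail:

Step 10. The organolithium addition may lose chemoselectivity (attack on, or enolization of, the wrong aldehyde). The 2-(silylmethyl)allyl alkoxide may ionize or protodesilylate before the Lewis acid closes the ring. The tethered allylsilane may attack the wrong face of the C6 carbonyl.

Step 7. The hindered ketone may enolize toward C5 with β-elimination of the silyloxy group, or be reduced by β-hydride transfer, instead of undergoing addition. The fallback sets out from 9 and comes back at 11. It replaces the preformed basic organometallic by a samarium Barbier coupling (SmI2, 2-iodopropane, HMPA, THF, rt), a non-basic single-electron union of ketone and alkyl iodide that should deliver the isopropyl group to the same face, anti to the C5 substituent. This fallback makes no compound outside the list (none F0).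

Step 1. Enantiofacial discrimination may be insufficient for a cyclic enone that has no α-substituent, and conjugate reduction by borane may compete. The fallback sets out from 1 and comes back at 2. Luche reduction (NaBH4, CeCl3·7H2O, MeOH, 0 °C) should give racemic 3-methylcyclopent-2-en-1-ol F1. Lipase-catalysed kinetic resolution (Burkholderia cepacia lipase, vinyl acetate, tert-butyl methyl ether, rt, stopped just past half conversion) should acetylate the (R)-enantiomer to (R)-3-methylcyclopent-2-en-1-yl acetate F2 and leave the (S)-alcohol 2, which is separated by chromatography.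

Further compounds
F0 | step 7 | none | none
F1 | step 1 | racemic 3-methylcyclopent-2-en-1-ol | CC1=CC(O)CC1
F2 | step 1 | (R)-3-methylcyclopent-2-en-1-yl acetate | CC1=C[C@H](OC(C)=O)CC1
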